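**Plan**

- Retrosynthesis: first cut the C(sp)–C(sp2) bond of the enyne (ring-bearing terminal alkyne + (E)-1-iodoundeca-1,10-diene). Then cut the 1,2-dioxane in one operation at C4–C5, C3–O and C6–O, back to 2-methoxyhept-1-en-6-yne, methyl but-3-enoate and O2.
- Enabling feature: in the 1,2-dioxane ring the two oxygen-bearing carbons sit 1,4 across the C4–C5 bond. C6 is a methoxy peroxyketal (the oxocarbenium ion of a 2-methoxy-1-alkene) and C3 is a secondary carbon, so the ring is a tail-to-tail union of the C=C units C5=C6 and C4=C3, capped by O–O.
- Forward order: enol ether in two steps from methyl vinyl ether; photo-oxidative aerobic annulation makes the C4–C5 bond and the dioxane ring; enantiomer separation; the chain is joined last by Sonogashira coupling.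
- Stereochemistry: C6 relative to C3 by acid equilibration of the peroxyketal (axial OMe, equatorial CH2CO2Me, i.e. OMe cis to CH2CO2Me as in the target). C3 absolute by resolution on a chiral stationary phase. The (E)-alkene comes from a Takai olefination.

Key step: step 3

Remark: C3 is created by O2 capture at a free secondary radical, which cannot be steered reliably, so the ring is made as the racemate of the correct relative configuration and the enantiomers are separated in the next step.

Step 1
Reactants: 1 methyl vinyl ether; 2 1-bromo-3-chloropropane
Product: 4 5-chloro-2-methoxypent-1-ene, via 1-methoxyvinyllithium 3 (not isolated)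
Conditions: t-BuLi, THF, −78 to 0 °C; then 2, THF/DMPU, −78 to 23 °C
Reagents that add atoms: none
Why: α-Lithiation of methyl vinyl ether gives the acyl-anion equivalent 1-methoxyvinyllithium, which is alkylated (SN2) at the more reactive carbon–bromine terminus of 2 and so should give the 2-methoxy-1-alkene regiospecifically, with no internal enol ether isomer possible.

Step 2
Reactants: 4 5-chloro-2-methoxypent-1-ene
Product: 5 2-methoxyhept-1-en-6-yne
Conditions: lithium acetylide–ethylenediamine complex, DMSO, 23 °C
Reagents that add atoms: lithium acetylide–ethylenediamine complex, [Li+].[C-]#C.NCCN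
Why: Acetylide alkylation (SN2 at the primary chloride in DMSO) should install the terminal alkyne while the base-stable enol ether stays untouched.

Step 3
Reactants: 5 2-methoxyhept-1-en-6-yne; 6 methyl but-3-enoate
Product: 8 racemic methyl 2-[(3S*,6R*)-6-methoxy-6-(pent-4-yn-1-yl)-1,2-dioxan-3-yl]acetate, via kinetic C6-epimer mixture of the dioxane 7 (not isolated)
Conditions: 9-mesityl-10-methylacridinium tetrafluoroborate (5 mol %), O2 (1 atm), 6 (15 equiv), MeNO2, 450 nm LEDs, 0 °C, slow addition of 5; then concentrate; p-TsOH (10 mol %), MeOH, 4 Å MS, 23 °C
Reagents that add atoms: dioxygen, O=O; methanol, CO (exchanges the acetal methoxy group during the equilibration)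
Why: Proposed new method: the excited acridinium should oxidise only the enol ether C=C of 5 (by far the most electron-rich π bond; the alkyne, the alkene of 6 and the product peroxide lie out of its reach) to a radical cation with spin on the terminal CH2 and charge on the methoxy-bearing carbon, and this CH2 adds to the unsubstituted terminus of 6 to forge the C4–C5 bond, leaving a 1,4-distonic species (oxocarbenium ion at the future C6, secondary radical at the future C3). The secondary radical captures O2 at near diffusion rate, the peroxyl radical is reduced by the acridinyl radical (closing the photoredox cycle), and the peroxide oxygen adds to the oxocarbenium carbon in a 6-exo-trig closure, so the 1,2-dioxane ring with its methoxy peroxyketal is assembled as a formal [2+2+2] annulation of two alkenes and O2. The closest known reaction types are the oxidative radical-cation [2+2] cycloadditions of enol ethers with unactivated terminal alkenes, which show the same tail-to-tail C–C bond formation, and the aerobic radical-cation [2+2+2] cycloadditions of styrenes and 1,1-diarylethenes, which intercept the same kind of 1,4-distonic intermediate with O2 to give 1,2-dioxanes. C3 arises by O2 capture at an acyclic radical and is therefore formed racemic (its absolute configuration is secured in step 4), whereas C6 is set under thermodynamic control in the TsOH/MeOH stage, where reversible ionisation to the cyclic peroxycarbenium ion should funnel both C6 epimers and any hydroxy or open-chain ketal congeners to the isomer with axial OMe (anomeric effect) and equatorial CH2CO2Me, the relative configuration of the target. The step needs cross-coupling to beat homo-coupling of the enol ether, and C–C bond formation to precede oxygenation of the radical cation; the first is secured by slow addition of 5 into a large excess of 6, the second by the sluggish reaction of alkene radical cations with triplet O2 compared with neutral alkyl radicals. The regiochemistry follows from formation of the more stable secondary radical and of the oxocarbenium ion.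

Step 4
Reactants: 8 racemic methyl 2-[(3S*,6R*)-6-methoxy-6-(pent-4-yn-1-yl)-1,2-dioxan-3-yl]acetate
Product: 9 methyl 2-[(3S,6R)-6-methoxy-6-(pent-4-yn-1-yl)-1,2-dioxan-3-yl]acetate
Conditions: preparative supercritical-fluid chromatography, amylose tris(3,5-dimethylphenylcarbamate) stationary phase, CO2/MeOH, 30 °C
Reagents that add atoms: none
Why: Resolution of enantiomers on a polysaccharide carbamate phase, which routinely separates small neutral esters of this kind, should deliver the (3S,6R) enantiomer, to be assigned by vibrational circular dichroism or by carrying a sample through step 6 and comparing the sign of optical rotation with the natural target.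

Step 5
Reactants: 10 dec-9-enal
Product: 11 (E)-1-iodoundeca-1,10-diene
Conditions: CrCl2 (6 equiv), CHI3 (2 equiv), THF/1,4-dioxane, 0 to 23 °C
Reagents that add atoms: iodoform, IC(I)I
Why: Takai olefination (geminal dichromium species from CHI3 and CrCl2) should convert the aldehyde into the (E)-vinyl iodide with high E selectivity and leave the terminal alkene untouched.

Step 6
Reactants: 9 methyl 2-[(3S,6R)-6-methoxy-6-(pent-4-yn-1-yl)-1,2-dioxan-3-yl]acetate; 11 (E)-1-iodoundeca-1,10-diene
Product: 12 methyl 2-[(3S,6R)-6-[(6E)-hexadeca-6,15-dien-4-yn-1-yl]-6-methoxy-1,2-dioxan-3-yl]acetate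
Conditions: Pd(PPh3)4 (5 mol %), CuI (10 mol %), i-Pr2NH, THF, degassed, 23 °C
Reagents that add atoms: none
Why: Sonogashira coupling of the terminal alkyne with the (E)-vinyl iodide should proceed at room temperature with retention of alkene geometry under conditions (zerovalent palladium, CuI, secondary amine) that dialkyl peroxides and peroxyketals of this type tolerate, and no stereocenter is touched.

**Compound list**

1 | methyl vinyl ether | COC=C | starting material
2 | 1-bromo-3-chloropropane | ClCCCBr | starting material
3 | 1-methoxyvinyllithium | [Li]C(=C)OC | intermediate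
4 | 5-chloro-2-methoxypent-1-ene | C=C(OC)CCCCl | intermediate
5 | 2-methoxyhept-1-en-6-yne | C=C(OC)CCCC#C | intermediate
6 | methyl but-3-enoate | C=CCC(=O)OC | starting material
7 | methyl 2-[6-methoxy-6-(pent-4-yn-1-yl)-1,2-dioxan-3-yl]acetate, kinetic mixture of C6 epimers, racemic | C#CCCCC1(OC)CCC(CC(=O)OC)OO1 | intermediate
8 | racemic methyl 2-[(3S*,6R*)-6-methoxy-6-(pent-4-yn-1-yl)-1,2-dioxan-3-yl]acetate | C#CCCC[C@]1(OC)CC[C@@H](CC(=O)OC)OO1.C#CCCC[C@@]1(OC)CC[C@H](CC(=O)OC)OO1 | intermediate
9 | methyl 2-[(3S,6R)-6-methoxy-6-(pent-4-yn-1-yl)-1,2-dioxan-3-yl]acetate | C#CCCC[C@]1(OC)CC[C@@H](CC(=O)OC)OO1 | intermediate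
10 | dec-9-enal | C=CCCCCCCCC=O | starting material
11 | (E)-1-iodoundeca-1,10-diene | C=CCCCCCCC/C=C/I | intermediate
12 | methyl 2-[(3S,6R)-6-[(6E)-hexadeca-6,15-dien-4-yn-1-yl]-6-methoxy-1,2-dioxan-3-yl]acetate | C=CCCCCCCC/C=C/C#CCCC[C@]1(OC)CC[C@@H](CC(=O)OC)OO1 | target

**Step count and risks**

Total steps: 6. Longest linear sequence: 5 (steps 1, 2, 3, 4, 6); step 5 makes the coupling partner.

Steps most likely to fail:

Step 3 (labelled step). Oxidative homo-coupling of the enol ether and its cleavage through a dioxetane may outrun cross addition to the unactivated alkene. The fallback uses known chemistry, sets out from 5 and returns at 8. Mild acid hydrolysis of 5 (oxalic acid, wet THF) gives hept-6-yn-2-one F1. Its kinetic lithium enolate (lithium diisopropylamide, THF, −78 °C) is alkylated at the methyl carbon by methyl (E)-4-bromobut-2-enoate to give methyl (2E)-6-oxoundec-2-en-10-ynoate F2, which makes the same C4–C5 bond by enolate alkylation. Urea–hydrogen peroxide and Sc(OTf)3 in MeOH convert the ketone into methyl (2E)-6-hydroperoxy-6-methoxyundec-2-en-10-ynoate F3. Its hydroperoxide closes the ring by 6-exo oxa-Michael addition (Et2NH, CF3CH2OH) to the epimer mixture 7, and the TsOH/MeOH stage of step 3 then gives 8.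

Step 4. Incomplete separation of the enantiomers, or epimerisation at the peroxyketal carbon on the column, would erode optical purity. The fallback sets out from 8 and returns at 9. Acid-catalysed alkoxy exchange at the peroxyketal with (1R,2S,5R)-menthol (p-TsOH, CH2Cl2, 5 Å MS to remove MeOH) turns the enantiomers into the diastereomeric menthyl peroxyketals, methyl 2-[(3S,6R)-6-{[(1R,2S,5R)-5-methyl-2-(propan-2-yl)cyclohexyl]oxy}-6-(pent-4-yn-1-yl)-1,2-dioxan-3-yl]acetate F4 and its (3R,6S) ring diastereomer F5. These are separated on silica or by crystallisation, and F4 is returned to 9 by exchange in MeOH with p-TsOH.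

Step 6. Reductive O–O cleavage by zerovalent palladium or free phosphine, or oxidative homocoupling of the alkyne, may consume the peroxide. The fallback sets out from 5 and 11 and returns at 12. The Sonogashira coupling is run before any peroxide exists and gives (8E)-2-methoxyoctadeca-1,8,17-trien-6-yne F6. The conditions of step 3 with 6 then give first the kinetic C6-epimer mixture of the full-chain dioxane F7 and, after the TsOH/MeOH stage, racemic target F8. This is resolved on the chiral phase of step 4 to give 12.

Further compounds
F1 | step 3 | hept-6-yn-2-one | C#CCCCC(C)=O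
F2 | step 3 | methyl (2E)-6-oxoundec-2-en-10-ynoate | C#CCCCC(=O)CC/C=C/C(=O)OC
F3 | step 3 | methyl (2E)-6-hydroperoxy-6-methoxyundec-2-en-10-ynoate, racemic | C#CCCCC(OC)(OO)CC/C=C/C(=O)OC
F4 | step 4 | methyl 2-[(3S,6R)-6-{[(1R,2S,5R)-5-methyl-2-(propan-2-yl)cyclohexyl]oxy}-6-(pent-4-yn-1-yl)-1,2-dioxan-3-yl]acetate | C#CCCC[C@]1(O[C@@H]2C[C@H](C)CC[C@H]2C(C)C)CC[C@@H](CC(=O)OC)OO1
F5 | step 4 | methyl 2-[(3R,6S)-6-{[(1R,2S,5R)-5-methyl-2-(propan-2-yl)cyclohexyl]oxy}-6-(pent-4-yn-1-yl)-1,2-dioxan-3-yl]acetate | C#CCCC[C@@]1(O[C@@H]2C[C@H](C)CC[C@H]2C(C)C)CC[C@H](CC(=O)OC)OO1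
F6 | step 6 | (8E)-2-methoxyoctadeca-1,8,17-trien-6-yne | C=CCCCCCCC/C=C/C#CCCCC(=C)OC
F7 | step 6 | methyl 2-[6-[(6E)-hexadeca-6,15-dien-4-yn-1-yl]-6-methoxy-1,2-dioxan-3-yl]acetate, kinetic mixture of C6 epimers, racemic | C=CCCCCCCC/C=C/C#CCCCC1(OC)CCC(CC(=O)OC)OO1
F8 | step 6 | racemic target | C=CCCCCCCC/C=C/C#CCCC[C@]1(OC)CC[C@@H](CC(=O)OC)OO1.C=CCCCCCCC/C=C/C#CCCC[C@@]1(OC)CC[C@H](CC(=O)OC)OO1
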